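**Strategy.** Everything rests on making ring C of the middle oritin unit (O1, C2, C3, C4, C4a, C8a) from a trans-2,3-dihydrobenzofuran that already carries, at its C3, C6 of the lower epioritin-4α-ol unit. The key step ionises the exocyclic p-benzyloxybenzylic carbinol; O1 bridges to that carbon as an aryl-oxiranium ion and acetate opens it at the old furan C2. This 1,2-shift of O1 exploits the vicinal O1/3-OH pair on C2/C3: it enlarges the five-membered ring to the pyran and sets C2 and C3 trans to each other and to the C4 aryl bond, fixed earlier by an auxiliary-controlled [4+1] annulation. The upper unit is added afterwards by aryllithium addition to a 4-ketone and ionic deoxygenation.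

Key step: step 16

Remark on names: oritin = (2R,3S)-7,8,4'-trihydroxyflavan-3-ol (2,3-trans); epioritin-4α-ol = (2R,3R,4R)-7,8,4'-trihydroxyflavan-3,4-diol (all-cis); α is the face of the C2 aryl group, β the opposite face; Bn = benzyl, TBS = tert-butyldimethylsilyl; "lower-unit-6-yl" is the chroman-6-yl group of 13 with the bromine replaced by the bond.

Assumption: the ligand antipode in step 4 and the cinchona auxiliary in step 14 are taken as those that give the configurations drawn; if the opposite sense is found, the other ligand antipode or the quinine-derived salt is used.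

**Route**

Step 1
Reactants: 1 2',3',4'-trihydroxyacetophenone
Product: 2 1-[3,4-bis(benzyloxy)-2-hydroxyphenyl]ethanone
Conditions: BnBr (2.1 equiv), K2CO3, DMF, rt
Reagents that add atoms: benzyl bromide, BrCc1ccccc1
Why: Williamson etherification; the 2-hydroxyl is hydrogen-bonded to the acetyl group and least nucleophilic, so only O3 and O4 are benzylated.

Step 2
Reactants: 2 1-[3,4-bis(benzyloxy)-2-hydroxyphenyl]ethanone
Product: 3 1-[3,4-bis(benzyloxy)-5-bromo-2-hydroxyphenyl]ethanone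
Conditions: N-bromosuccinimide, MeCN, 0 °C to rt
Reagents that add atoms: N-bromosuccinimide, O=C1CCC(=O)N1Br
Why: Electrophilic aromatic bromination goes para to the free phenol (and ortho to a benzyloxy group), the position that becomes C6 of the flavan.

Step 3
Reactants: 3 1-[3,4-bis(benzyloxy)-5-bromo-2-hydroxyphenyl]ethanone
Product: 5 7,8-bis(benzyloxy)-6-bromo-4H-chromen-4-one, via enaminone 4 (not isolated)
Conditions: Me2NCH(OMe)2, toluene, 90 °C; then conc. HCl, CH2Cl2, rt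
Reagents that add atoms: N,N-dimethylformamide dimethyl acetal, COC(OC)N(C)C
Why: Condensation of the methyl ketone with the amide acetal gives the enaminone, and acid-promoted addition of the phenol with loss of dimethylamine closes the chromone (6-endo addition–elimination).

Step 4
Reactants: 5 7,8-bis(benzyloxy)-6-bromo-4H-chromen-4-one; 6 [4-(benzyloxy)phenyl]boronic acid
Product: 7 (2S)-7,8-bis(benzyloxy)-2-[4-(benzyloxy)phenyl]-6-bromochroman-4-one
Conditions: Pd(OCOCF3)2 (5 mol%), (R)-4-tert-butyl-2-(pyridin-2-yl)-4,5-dihydrooxazole (6 mol%), NH4PF6, H2O, ClCH2CH2Cl, 60 °C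
Reagents that add atoms: none
Why: Enantioselective conjugate addition of the arylboronic acid to the chromone by a cationic divalent palladium pyridine–oxazoline catalyst sets C2 through the ligand; the aryl bromide is inert because no zerovalent palladium is formed.

Step 5
Reactants: 7 (2S)-7,8-bis(benzyloxy)-2-[4-(benzyloxy)phenyl]-6-bromochroman-4-one
Product: 9 (2R,3R)-7,8-bis(benzyloxy)-2-[4-(benzyloxy)phenyl]-6-bromo-3-(tert-butyldimethylsilyloxy)chroman-4-one (2,3-trans), via silyl enol ether 8 (not isolated)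
Conditions: TBSOTf, Et3N, CH2Cl2, 0 °C; then m-CPBA, NaHCO3, CH2Cl2, −20 °C to rt
Reagents that add atoms: tert-butyldimethylsilyl trifluoromethanesulfonate, CC(C)(C)[Si](C)(C)OS(=O)(=O)C(F)(F)F; m-chloroperbenzoic acid, OOC(=O)c1cccc(Cl)c1
Why: Rubottom oxidation; the silyl enol ether is epoxidised on the face opposite the C2 aryl group and the silyl group migrates to the new oxygen, which sets C3 trans to C2 and gives the 3-O-silyl ketone directly.

Step 6
Reactants: 9 (2R,3R)-7,8-bis(benzyloxy)-2-[4-(benzyloxy)phenyl]-6-bromo-3-(tert-butyldimethylsilyloxy)chroman-4-one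
Product: 11 (2R,3S)-7,8-bis(benzyloxy)-2-[4-(benzyloxy)phenyl]-6-bromo-3-(tert-butyldimethylsilyloxy)chroman-4-one (2,3-cis), via lithium enolate 10 (not isolated)
Conditions: LiN(SiMe3)2, THF, −78 °C; then AcOH in THF, −78 °C (inverse quench)
Reagents that add atoms: none
Why: Kinetic protonation of the enolate; the C2 aryl group sits pseudo-axial next to the planar C3 (allylic 1,2-strain), so the proton enters from the opposite face and leaves the silyloxy group cis to the aryl group.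

Step 7
Reactants: 11 (2R,3S)-7,8-bis(benzyloxy)-2-[4-(benzyloxy)phenyl]-6-bromo-3-(tert-butyldimethylsilyloxy)chroman-4-one
Product: 12 (2R,3R,4R)-7,8-bis(benzyloxy)-2-[4-(benzyloxy)phenyl]-6-bromo-3-(tert-butyldimethylsilyloxy)chroman-4-ol (all-cis)
Conditions: NaBH4, CeCl3·7H2O, MeOH/THF, −40 °C
Reagents that add atoms: none
Why: Luche reduction; hydride attacks C4 from the face opposite the C2 aryl and axial C3 silyloxy groups, which gives the all-cis 3,4-dioxygen pattern of the lower unit without epimerising C3.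

Step 8
Reactants: 12 (2R,3R,4R)-7,8-bis(benzyloxy)-2-[4-(benzyloxy)phenyl]-6-bromo-3-(tert-butyldimethylsilyloxy)chroman-4-ol
Product: 13 (2R,3S,4R)-7,8-bis(benzyloxy)-2-[4-(benzyloxy)phenyl]-6-bromo-3,4-bis(tert-butyldimethylsilyloxy)chromane (all-cis; lower-unit bromide)
Conditions: TBSOTf, 2,6-lutidine, CH2Cl2, 0 °C to rt
Reagents that add atoms: tert-butyldimethylsilyl trifluoromethanesulfonate, CC(C)(C)[Si](C)(C)OS(=O)(=O)C(F)(F)F
Why: Silylation of the hindered benzylic hydroxyl with the silyl triflate makes the unit compatible with organolithium chemistry; any O3/O4 silyl migration in step 7 is levelled here.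

Step 9
Reactants: 14 2,3,4-trihydroxybenzaldehyde
Product: 15 3,4-bis(benzyloxy)-2-hydroxybenzaldehyde
Conditions: BnBr (2.1 equiv), K2CO3, DMF, rt
Reagents that add atoms: benzyl bromide, BrCc1ccccc1
Why: Williamson etherification; the chelated 2-hydroxyl stays free, as in step 1.

Step 10
Reactants: 15 3,4-bis(benzyloxy)-2-hydroxybenzaldehyde
Product: 16 3,4-bis(benzyloxy)-5-bromo-2-hydroxybenzaldehyde
Conditions: N-bromosuccinimide, MeCN, 0 °C to rt
Reagents that add atoms: N-bromosuccinimide, O=C1CCC(=O)N1Br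
Why: Electrophilic bromination para to the free phenol installs the handle that later becomes C6–Li of the middle unit.

Step 11
Reactants: 17 2-bromo-1-[4-(benzyloxy)phenyl]ethanone; 18 quinidine
Product: 19 N-{2-[4-(benzyloxy)phenyl]-2-oxoethyl}quinidinium bromide
Conditions: THF, rt
Reagents that add atoms: none
Why: Menshutkin quaternisation of the quinuclidine nitrogen by the α-bromo ketone gives the chiral ammonium salt that serves as ylide precursor.

Step 12
Reactants: 13 lower-unit bromide; 16 3,4-bis(benzyloxy)-5-bromo-2-hydroxybenzaldehyde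
Product: 21 [3,4-bis(benzyloxy)-5-bromo-2-hydroxyphenyl](lower-unit-6-yl)methanol (mixture of carbinol epimers), via aryllithium 20 (not isolated)
Conditions: t-BuLi (2.1 equiv), THF, −78 °C; then sodium salt of 16 (from NaH, THF), −78 to −20 °C; aq. NH4Cl
Reagents that add atoms: none
Why: Bromine–lithium exchange gives the C6 aryllithium of the lower unit, which adds to the aldehyde of the preformed phenoxide faster than it exchanges with the second aryl bromide; the new carbinol centre is erased in step 14.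

Step 13
Reactants: 21 [3,4-bis(benzyloxy)-5-bromo-2-hydroxyphenyl](lower-unit-6-yl)methanol
Product: 22 2,3-bis(benzyloxy)-4-bromo-6-[(lower-unit-6-yl)(4-methylphenylsulfonyl)methyl]phenol (mixture of epimers)
Conditions: TolSO2Na, HCO2H, CH2Cl2/H2O, rt
Reagents that add atoms: sodium 4-methylbenzenesulfinate, Cc1ccc(S(=O)[O-])cc1.[Na+]
Why: The doubly activated benzhydrol ionises under weak acid (protonated o-quinone methide) and is captured at sulfur by sulfinate, which installs a leaving group that releases the o-quinone methide under mild base.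

Step 14
Reactants: 22 2,3-bis(benzyloxy)-4-bromo-6-[(lower-unit-6-yl)(4-methylphenylsulfonyl)methyl]phenol; 19 N-{2-[4-(benzyloxy)phenyl]-2-oxoethyl}quinidinium bromide
Product: 24 [(2R,3R)-6,7-bis(benzyloxy)-5-bromo-3-(lower-unit-6-yl)-2,3-dihydro-1-benzofuran-2-yl][4-(benzyloxy)phenyl]methanone (2,3-trans), via o-quinone methide 23 (not isolated)
Conditions: Cs2CO3, CH2Cl2, rt
Reagents that add atoms: none
Why: Formal [4+1] annulation; base eliminates sulfinate to the o-quinone methide, the cinchona-derived ammonium ylide adds to the methide carbon and the phenoxide displaces the amine (5-exo-tet), which gives the trans-dihydrobenzofuran with both new centres set by the chiral ammonium group.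

Step 15
Reactants: 24 [(2R,3R)-6,7-bis(benzyloxy)-5-bromo-3-(lower-unit-6-yl)-2,3-dihydro-1-benzofuran-2-yl][4-(benzyloxy)phenyl]methanone
Product: 25 (S)-[(2R,3R)-6,7-bis(benzyloxy)-5-bromo-3-(lower-unit-6-yl)-2,3-dihydro-1-benzofuran-2-yl][4-(benzyloxy)phenyl]methanol
Conditions: Zn(BH4)2, Et2O/THF, −30 °C
Reagents that add atoms: none
Why: Chelation-controlled reduction (zinc bridges the carbonyl and ring oxygens) gives the anti carbinol, the epimer matched for backside attack by O1 in step 16; the other epimer would converge to the same product under the ionising conditions.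

Step 16
Reactants: 25 (S)-[(2R,3R)-6,7-bis(benzyloxy)-5-bromo-3-(lower-unit-6-yl)-2,3-dihydro-1-benzofuran-2-yl][4-(benzyloxy)phenyl]methanol
Product: 28 6-bromo-7,8,4'-tri-O-benzyloritin-(4α→6)-[7,8,4'-tri-O-benzyl-3,4-bis-O-TBS-epioritin-4α-ol], via aryl-oxiranium acetate 26 (not isolated), via 3-O-acetyl dimer 27 (not isolated)
Conditions: Zn(OAc)2, AcOH/1,4-dioxane/H2O, 60 °C; then K2CO3, MeOH, rt
Reagents that add atoms: acetic acid, CC(=O)O; water, O
Why: Under zinc acetate/acetic acid the p-benzyloxybenzylic hydroxyl ionises with backside participation of ring oxygen O1 to a bicyclic aryl-oxiranium ion, and acetate (or water) opens it at the former furan C2 with inversion, so that O1 ends on the benzylic carbon (flavan C2) and the new oxygen on C3. The closest known reaction type is the zinc acetate-mediated oxiranium ring expansion of 2-(1-sulfonyloxyalkyl)tetrahydrofurans to 3-acetoxytetrahydropyrans and the acid-induced isomerisation of 2-(1-hydroxyalkyl)-2,3-dihydrobenzofurans to chroman-3-ols. The pyran ring is closed by ring enlargement of the dihydrofuran (3-exo-tet bridging by O1, then cleavage of the O1–C bond that was endocyclic to the five-membered ring). C2 is set by inversion at the carbinol carbon and, if the cation is free, by the preference for the trans-disubstituted oxiranium ion; C3 is set by inversion at the furan C2 fixed in step 14; C4 is carried through unchanged, so the 2,3-trans-3,4-trans array follows from the trans-dihydrobenzofuran. The step needs opening of the oxiranium ion at the non-benzylic carbon: attack at the benzylic carbon only regenerates a benzylic ester or alcohol that re-ionises, whereas the chroman-3-yl acetate is inert and less strained, so the equilibrium drains to the six-membered ring. The buffered medium should leave silyl and benzyl ethers intact and trap the cation before it loses a proton.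

Step 17
Reactants: 28 6-bromo-7,8,4'-tri-O-benzyloritin-(4α→6)-[7,8,4'-tri-O-benzyl-3,4-bis-O-TBS-epioritin-4α-ol]; 9 (2R,3R)-7,8-bis(benzyloxy)-2-[4-(benzyloxy)phenyl]-6-bromo-3-(tert-butyldimethylsilyloxy)chroman-4-one
Product: 30 [6-bromo-7,8,4'-tri-O-benzyl-3-O-TBS-4β-hydroxyoritin]-(4α→6)-[7,8,4'-tri-O-benzyloritin]-(4α→6)-[7,8,4'-tri-O-benzyl-3,4-bis-O-TBS-epioritin-4α-ol], via dilithio derivative 29 (not isolated)
Conditions: n-BuLi (1.0 equiv) then t-BuLi (2.1 equiv), THF, −78 °C; then 9, −78 to −40 °C; aq. NH4Cl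
Reagents that add atoms: none
Why: Deprotonation of the 3-hydroxyl and bromine–lithium exchange give the C6 aryllithium of the middle unit, which adds to the ketone from the face opposite the C3 silyloxy group; the aryl bromide of 9 remains as a blocking group at C6 of the upper unit.

Step 18
Reactants: 30 tertiary alcohol
Product: 31 [6-bromo-7,8,4'-tri-O-benzyl-3-O-TBS-oritin]-(4β→6)-[7,8,4'-tri-O-benzyloritin]-(4α→6)-[7,8,4'-tri-O-benzyl-3,4-bis-O-TBS-epioritin-4α-ol]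
Conditions: n-Bu3SnH, CF3CO2H, CH2Cl2, −40 to 0 °C
Reagents that add atoms: none
Why: Ionic hydrogenation; acid ionises the tertiary bis-benzylic alcohol far faster than any other C–O bond, and the tin hydride attacks the diarylmethyl cation anti to the pseudo-axial C3 silyloxy group, which places the aryl group cis to O3 (3,4-cis, 4β).

Step 19
Reactants: 31 protected trimer
Product: 32 [6-bromo-7,8,4'-tri-O-benzyloritin]-(4β→6)-[7,8,4'-tri-O-benzyloritin]-(4α→6)-[7,8,4'-tri-O-benzylepioritin-4α-ol]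
Conditions: Bu4NF, AcOH, THF, 40 °C
Reagents that add atoms: none
Why: Fluoride cleaves the three silyl ethers while benzyl ethers and the aryl bromide are untouched.

Step 20
Reactants: 32 nona-O-benzyl bromo trimer
Product: 33 oritin-(4β→6)-oritin-(4α→6)-epioritin-4α-ol (CNP0140823.3)
Conditions: H2 (1 atm), Pd(OH)2/C, sodium acetate, THF/MeOH, rt
Reagents that add atoms: none
Why: Hydrogenolysis removes the nine benzyl ethers and the blocking aryl bromide in one operation, and sodium acetate takes up the hydrogen bromide so that the acid-sensitive benzylic 4-hydroxyl should survive.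

**Compound list**

1 | 2',3',4'-trihydroxyacetophenone | CC(=O)c1ccc(O)c(O)c1O | starting material
2 | 1-[3,4-bis(benzyloxy)-2-hydroxyphenyl]ethanone | CC(=O)c1ccc(OCc2ccccc2)c(OCc2ccccc2)c1O | intermediate
3 | 1-[3,4-bis(benzyloxy)-5-bromo-2-hydroxyphenyl]ethanone | CC(=O)c1cc(Br)c(OCc2ccccc2)c(OCc2ccccc2)c1O | intermediate
4 | (E)-1-[3,4-bis(benzyloxy)-5-bromo-2-hydroxyphenyl]-3-(dimethylamino)prop-2-en-1-one | CN(C)/C=C/C(=O)c1cc(Br)c(OCc2ccccc2)c(OCc2ccccc2)c1O | intermediate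
5 | 7,8-bis(benzyloxy)-6-bromo-4H-chromen-4-one | O=c1ccoc2c(OCc3ccccc3)c(OCc3ccccc3)c(Br)cc12 | intermediate
6 | [4-(benzyloxy)phenyl]boronic acid | OB(O)c1ccc(OCc2ccccc2)cc1 | starting material
7 | (2S)-7,8-bis(benzyloxy)-2-[4-(benzyloxy)phenyl]-6-bromochroman-4-one | O=C1C[C@@H](c2ccc(OCc3ccccc3)cc2)Oc2c(OCc3ccccc3)c(OCc3ccccc3)c(Br)cc12 | intermediate
8 | (2S)-7,8-bis(benzyloxy)-2-[4-(benzyloxy)phenyl]-6-bromo-4-(tert-butyldimethylsilyloxy)-2H-chromene | CC(C)(C)[Si](C)(C)OC1=C[C@@H](c2ccc(OCc3ccccc3)cc2)Oc2c(OCc3ccccc3)c(OCc3ccccc3)c(Br)cc12 | intermediate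
9 | (2R,3R)-7,8-bis(benzyloxy)-2-[4-(benzyloxy)phenyl]-6-bromo-3-(tert-butyldimethylsilyloxy)chroman-4-one (2,3-trans) | O=C1[C@H](O[Si](C)(C)C(C)(C)C)[C@@H](c2ccc(OCc3ccccc3)cc2)Oc2c(OCc3ccccc3)c(OCc3ccccc3)c(Br)cc12 | intermediate
10 | lithium (2R)-7,8-bis(benzyloxy)-2-[4-(benzyloxy)phenyl]-6-bromo-3-(tert-butyldimethylsilyloxy)-2H-chromen-4-olate | [Li]OC1=C(O[Si](C)(C)C(C)(C)C)[C@@H](c2ccc(OCc3ccccc3)cc2)Oc2c(OCc3ccccc3)c(OCc3ccccc3)c(Br)cc12 | intermediate
11 | (2R,3S)-7,8-bis(benzyloxy)-2-[4-(benzyloxy)phenyl]-6-bromo-3-(tert-butyldimethylsilyloxy)chroman-4-one (2,3-cis) | O=C1[C@@H](O[Si](C)(C)C(C)(C)C)[C@@H](c2ccc(OCc3ccccc3)cc2)Oc2c(OCc3ccccc3)c(OCc3ccccc3)c(Br)cc12 | intermediate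
12 | (2R,3R,4R)-7,8-bis(benzyloxy)-2-[4-(benzyloxy)phenyl]-6-bromo-3-(tert-butyldimethylsilyloxy)chroman-4-ol (all-cis) | c9ccccc9COc1ccc([C@H]2Oc3c(cc(Br)c(OCc9ccccc9)c3OCc9ccccc9)[C@@H](O)[C@H]2O[Si](C)(C)C(C)(C)C)cc1 | intermediate
13 | (2R,3S,4R)-7,8-bis(benzyloxy)-2-[4-(benzyloxy)phenyl]-6-bromo-3,4-bis(tert-butyldimethylsilyloxy)chromane (all-cis; lower-unit bromide) | c9ccccc9COc1ccc([C@H]2Oc3c(cc(Br)c(OCc9ccccc9)c3OCc9ccccc9)[C@@H](O[Si](C)(C)C(C)(C)C)[C@H]2O[Si](C)(C)C(C)(C)C)cc1 | intermediate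
14 | 2,3,4-trihydroxybenzaldehyde | O=Cc1ccc(O)c(O)c1O | starting material
15 | 3,4-bis(benzyloxy)-2-hydroxybenzaldehyde | O=Cc1ccc(OCc2ccccc2)c(OCc2ccccc2)c1O | intermediate
16 | 3,4-bis(benzyloxy)-5-bromo-2-hydroxybenzaldehyde | O=Cc1cc(Br)c(OCc2ccccc2)c(OCc2ccccc2)c1O | intermediate
17 | 2-bromo-1-[4-(benzyloxy)phenyl]ethanone | O=C(CBr)c1ccc(OCc2ccccc2)cc1 | starting material
18 | quinidine | COc1ccc2nccc([C@@H]([C@H]3C[C@@H]4CCN3C[C@@H]4C=C)O)c2c1 | starting material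
19 | N-{2-[4-(benzyloxy)phenyl]-2-oxoethyl}quinidinium bromide (nitrogen configuration fixed by the bicycle) | COc1ccc2nccc([C@@H]([C@H]3C[C@@H]4CC[N+]3(CC(=O)c3ccc(OCc5ccccc5)cc3)C[C@@H]4C=C)O)c2c1.[Br-] | intermediate
20 | 6-lithio derivative of 13 (C6–Li in place of C6–Br) | c9ccccc9COc1ccc([C@H]2Oc3c(cc([Li])c(OCc9ccccc9)c3OCc9ccccc9)[C@@H](O[Si](C)(C)C(C)(C)C)[C@H]2O[Si](C)(C)C(C)(C)C)cc1 | intermediate
21 | [3,4-bis(benzyloxy)-5-bromo-2-hydroxyphenyl](lower-unit-6-yl)methanol (mixture of carbinol epimers) | c9ccccc9COc1ccc([C@H]2Oc3c(cc(C(O)c4cc(Br)c(OCc9ccccc9)c(OCc9ccccc9)c4O)c(OCc9ccccc9)c3OCc9ccccc9)[C@@H](O[Si](C)(C)C(C)(C)C)[C@H]2O[Si](C)(C)C(C)(C)C)cc1 | intermediate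
22 | 2,3-bis(benzyloxy)-4-bromo-6-[(lower-unit-6-yl)(4-methylphenylsulfonyl)methyl]phenol (mixture of epimers) | c9ccccc9COc1ccc([C@H]2Oc3c(cc(C(c4cc(Br)c(OCc9ccccc9)c(OCc9ccccc9)c4O)S(=O)(=O)c4ccc(C)cc4)c(OCc9ccccc9)c3OCc9ccccc9)[C@@H](O[Si](C)(C)C(C)(C)C)[C@H]2O[Si](C)(C)C(C)(C)C)cc1 | intermediate
23 | 2,3-bis(benzyloxy)-4-bromo-6-[(lower-unit-6-yl)methylidene]cyclohexa-2,4-dien-1-one (o-quinone methide, alkene geometry not defined) | c9ccccc9COc1ccc([C@H]2Oc3c(cc(C=C4C=C(Br)C(OCc9ccccc9)=C(OCc9ccccc9)C4=O)c(OCc9ccccc9)c3OCc9ccccc9)[C@@H](O[Si](C)(C)C(C)(C)C)[C@H]2O[Si](C)(C)C(C)(C)C)cc1 | intermediate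
24 | [(2R,3R)-6,7-bis(benzyloxy)-5-bromo-3-(lower-unit-6-yl)-2,3-dihydro-1-benzofuran-2-yl][4-(benzyloxy)phenyl]methanone (2,3-trans) | c9ccccc9COc1ccc([C@H]2Oc3c(cc([C@@H]4c5cc(Br)c(OCc9ccccc9)c(OCc9ccccc9)c5O[C@H]4C(=O)c4ccc(OCc9ccccc9)cc4)c(OCc9ccccc9)c3OCc9ccccc9)[C@@H](O[Si](C)(C)C(C)(C)C)[C@H]2O[Si](C)(C)C(C)(C)C)cc1 | intermediate
25 | (S)-[(2R,3R)-6,7-bis(benzyloxy)-5-bromo-3-(lower-unit-6-yl)-2,3-dihydro-1-benzofuran-2-yl][4-(benzyloxy)phenyl]methanol | c9ccccc9COc1ccc([C@H]2Oc3c(cc([C@@H]4c5cc(Br)c(OCc9ccccc9)c(OCc9ccccc9)c5O[C@H]4[C@@H](O)c4ccc(OCc9ccccc9)cc4)c(OCc9ccccc9)c3OCc9ccccc9)[C@@H](O[Si](C)(C)C(C)(C)C)[C@H]2O[Si](C)(C)C(C)(C)C)cc1 | intermediate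
26 | aryl-oxiranium acetate (O1 bridges furan C2 and the benzylic carbon; aryl and C3 chain trans on the three-membered ring) | c9ccccc9COc1ccc([C@H]2Oc3c(cc([C@@H]4c5cc(Br)c(OCc9ccccc9)c(OCc9ccccc9)c5[O+]6[C@H]4[C@H]6c4ccc(OCc9ccccc9)cc4)c(OCc9ccccc9)c3OCc9ccccc9)[C@@H](O[Si](C)(C)C(C)(C)C)[C@H]2O[Si](C)(C)C(C)(C)C)cc1.CC(=O)[O-] | intermediate
27 | 3-O-acetyl-6-bromo-7,8,4'-tri-O-benzyloritin-(4α→6)-[7,8,4'-tri-O-benzyl-3,4-bis-O-TBS-epioritin-4α-ol] | c9ccccc9COc1ccc([C@H]2Oc3c(cc([C@@H]4c5cc(Br)c(OCc9ccccc9)c(OCc9ccccc9)c5O[C@H](c5ccc(OCc9ccccc9)cc5)[C@H]4OC(C)=O)c(OCc9ccccc9)c3OCc9ccccc9)[C@@H](O[Si](C)(C)C(C)(C)C)[C@H]2O[Si](C)(C)C(C)(C)C)cc1 | intermediate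
28 | 6-bromo-7,8,4'-tri-O-benzyloritin-(4α→6)-[7,8,4'-tri-O-benzyl-3,4-bis-O-TBS-epioritin-4α-ol] | c9ccccc9COc1ccc([C@H]2Oc3c(cc([C@@H]4c5cc(Br)c(OCc9ccccc9)c(OCc9ccccc9)c5O[C@H](c5ccc(OCc9ccccc9)cc5)[C@H]4O)c(OCc9ccccc9)c3OCc9ccccc9)[C@@H](O[Si](C)(C)C(C)(C)C)[C@H]2O[Si](C)(C)C(C)(C)C)cc1 | intermediate
29 | dilithio derivative of 28 (C6–Li on the middle unit and 3-OLi) | c9ccccc9COc1ccc([C@H]2Oc3c(cc([C@@H]4c5cc([Li])c(OCc9ccccc9)c(OCc9ccccc9)c5O[C@H](c5ccc(OCc9ccccc9)cc5)[C@H]4O[Li])c(OCc9ccccc9)c3OCc9ccccc9)[C@@H](O[Si](C)(C)C(C)(C)C)[C@H]2O[Si](C)(C)C(C)(C)C)cc1 | intermediate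
30 | [6-bromo-7,8,4'-tri-O-benzyl-3-O-TBS-4β-hydroxyoritin]-(4α→6)-[7,8,4'-tri-O-benzyloritin]-(4α→6)-[7,8,4'-tri-O-benzyl-3,4-bis-O-TBS-epioritin-4α-ol] (tertiary alcohol) | c9ccccc9COc1ccc([C@H]2Oc3c(cc([C@@H]4c5cc([C@]6(O)c7cc(Br)c(OCc9ccccc9)c(OCc9ccccc9)c7O[C@H](c7ccc(OCc9ccccc9)cc7)[C@H]6O[Si](C)(C)C(C)(C)C)c(OCc9ccccc9)c(OCc9ccccc9)c5O[C@H](c5ccc(OCc9ccccc9)cc5)[C@H]4O)c(OCc9ccccc9)c3OCc9ccccc9)[C@@H](O[Si](C)(C)C(C)(C)C)[C@H]2O[Si](C)(C)C(C)(C)C)cc1 | intermediate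
31 | [6-bromo-7,8,4'-tri-O-benzyl-3-O-TBS-oritin]-(4β→6)-[7,8,4'-tri-O-benzyloritin]-(4α→6)-[7,8,4'-tri-O-benzyl-3,4-bis-O-TBS-epioritin-4α-ol] | c9ccccc9COc1ccc([C@H]2Oc3c(cc([C@@H]4c5cc([C@H]6c7cc(Br)c(OCc9ccccc9)c(OCc9ccccc9)c7O[C@H](c7ccc(OCc9ccccc9)cc7)[C@H]6O[Si](C)(C)C(C)(C)C)c(OCc9ccccc9)c(OCc9ccccc9)c5O[C@H](c5ccc(OCc9ccccc9)cc5)[C@H]4O)c(OCc9ccccc9)c3OCc9ccccc9)[C@@H](O[Si](C)(C)C(C)(C)C)[C@H]2O[Si](C)(C)C(C)(C)C)cc1 | intermediate
32 | [6-bromo-7,8,4'-tri-O-benzyloritin]-(4β→6)-[7,8,4'-tri-O-benzyloritin]-(4α→6)-[7,8,4'-tri-O-benzylepioritin-4α-ol] | c9ccccc9COc1ccc([C@H]2Oc3c(cc([C@@H]4c5cc([C@H]6c7cc(Br)c(OCc9ccccc9)c(OCc9ccccc9)c7O[C@H](c7ccc(OCc9ccccc9)cc7)[C@H]6O)c(OCc9ccccc9)c(OCc9ccccc9)c5O[C@H](c5ccc(OCc9ccccc9)cc5)[C@H]4O)c(OCc9ccccc9)c3OCc9ccccc9)[C@@H](O)[C@H]2O)cc1 | intermediate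
33 | oritin-(4β→6)-oritin-(4α→6)-epioritin-4α-ol (CNP0140823.3) | Oc1ccc([C@H]2Oc3c(cc([C@@H]4c5cc([C@H]6c7ccc(O)c(O)c7O[C@H](c7ccc(O)cc7)[C@H]6O)c(O)c(O)c5O[C@H](c5ccc(O)cc5)[C@H]4O)c(O)c3O)[C@@H](O)[C@H]2O)cc1 | target

**Step count.** Total: 20 steps. Longest linear sequence: 17 steps (steps 1–8, then 12–20); steps 9–10 and 11 are side branches, and ketone 9 is used twice (steps 6 and 17).

**Steps most likely to fail**

Step 16 (key step). The benzylic cation may lose a proton (elimination and aromatisation to a 2-benzylbenzofuran), acetate may return only to the benzylic carbon without net ring enlargement, or C4 of the silylated lower unit may ionise under the same acid.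

Step 18. Hydride may be delivered to the wrong face of the diarylmethyl cation (3,4-trans epimer), or the acid may also ionise C4 of the lower unit. Fallback: the C4–C6 bond is made by Friedel–Crafts arylation instead of ketone addition and deoxygenation. It sets out from 9 and from 28 (through 29) and comes back at 31. Ketone 9 is reduced with NaBH4 to (2R,3S,4R)-7,8-bis(benzyloxy)-2-[4-(benzyloxy)phenyl]-6-bromo-3-(tert-butyldimethylsilyloxy)chroman-4-ol F1 (3,4-trans). Dilithio compound 29 is protonated with methanol to 7,8,4'-tri-O-benzyloritin-(4α→6)-[7,8,4'-tri-O-benzyl-3,4-bis-O-TBS-epioritin-4α-ol] F2. BF3·OEt2 (CH2Cl2, −78 to −20 °C) ionises F1 at C4 and the cation is captured by C6 of the middle unit of F2. Both C4 epimers of the new bond are expected, and the 3,4-cis (4β) isomer 31 is separated by chromatography.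

Step 6. The enolate may undergo silyl migration or ring opening by β-elimination of the aryloxide, or protonation may return the trans ketone. Fallback: C3 is inverted by SN2 displacement instead of enolate protonation. It sets out from 9 and comes back at 13. Bu4NF/AcOH removes the silyl group to give (2R,3R)-7,8-bis(benzyloxy)-2-[4-(benzyloxy)phenyl]-6-bromo-3-hydroxychroman-4-one F3. Mitsunobu esterification (PPh3, diisopropyl azodicarboxylate, 4-nitrobenzoic acid) should invert C3 to give (2R,3S)-7,8-bis(benzyloxy)-2-[4-(benzyloxy)phenyl]-6-bromo-4-oxochroman-3-yl 4-nitrobenzoate F4. NaBH4/CeCl3·7H2O should reduce the ketone to (2R,3R,4R)-7,8-bis(benzyloxy)-2-[4-(benzyloxy)phenyl]-6-bromo-4-hydroxychroman-3-yl 4-nitrobenzoate F5. K2CO3/MeOH gives (2R,3R,4R)-7,8-bis(benzyloxy)-2-[4-(benzyloxy)phenyl]-6-bromochroman-3,4-diol F6. TBSOTf (2.5 equiv)/2,6-lutidine silylates both hydroxyls to give 13.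

Further compounds

F1 | step 18 | (2R,3S,4R)-7,8-bis(benzyloxy)-2-[4-(benzyloxy)phenyl]-6-bromo-3-(tert-butyldimethylsilyloxy)chroman-4-ol (2,3-trans-3,4-trans) | O[C@H]1[C@H](O[Si](C)(C)C(C)(C)C)[C@@H](c2ccc(OCc3ccccc3)cc2)Oc2c(OCc3ccccc3)c(OCc3ccccc3)c(Br)cc12
F2 | step 18 | 7,8,4'-tri-O-benzyloritin-(4α→6)-[7,8,4'-tri-O-benzyl-3,4-bis-O-TBS-epioritin-4α-ol] | c9ccccc9COc1ccc([C@H]2Oc3c(cc([C@@H]4c5ccc(OCc9ccccc9)c(OCc9ccccc9)c5O[C@H](c5ccc(OCc9ccccc9)cc5)[C@H]4O)c(OCc9ccccc9)c3OCc9ccccc9)[C@@H](O[Si](C)(C)C(C)(C)C)[C@H]2O[Si](C)(C)C(C)(C)C)cc1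
F3 | step 6 | (2R,3R)-7,8-bis(benzyloxy)-2-[4-(benzyloxy)phenyl]-6-bromo-3-hydroxychroman-4-one | O=C1[C@H](O)[C@@H](c2ccc(OCc3ccccc3)cc2)Oc2c(OCc3ccccc3)c(OCc3ccccc3)c(Br)cc12
F4 | step 6 | (2R,3S)-7,8-bis(benzyloxy)-2-[4-(benzyloxy)phenyl]-6-bromo-4-oxochroman-3-yl 4-nitrobenzoate (2,3-cis) | O=C1[C@@H](OC(=O)c2ccc(cc2)[N+](=O)[O-])[C@@H](c2ccc(OCc3ccccc3)cc2)Oc2c(OCc3ccccc3)c(OCc3ccccc3)c(Br)cc12
F5 | step 6 | (2R,3R,4R)-7,8-bis(benzyloxy)-2-[4-(benzyloxy)phenyl]-6-bromo-4-hydroxychroman-3-yl 4-nitrobenzoate (all-cis) | c9ccccc9COc1ccc([C@H]2Oc3c(cc(Br)c(OCc9ccccc9)c3OCc9ccccc9)[C@@H](O)[C@H]2OC(=O)c4ccc(cc4)[N+](=O)[O-])cc1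
F6 | step 6 | (2R,3R,4R)-7,8-bis(benzyloxy)-2-[4-(benzyloxy)phenyl]-6-bromochroman-3,4-diol (all-cis) | c9ccccc9COc1ccc([C@H]2Oc3c(cc(Br)c(OCc9ccccc9)c3OCc9ccccc9)[C@@H](O)[C@H]2O)cc1
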